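The target is assembled by an intramolecular Buchner reaction that builds the cyclopentane onto a dearomatised 2,5-dimethoxytoluene ring; the route is 15 steps, 14 in the longest linear sequence.

In daucane numbering (C1 quaternary fusion carbon, C5 fusion CH, C6 ester carbon, C9 free carbinol) the skeleton is cut at C1–C5 and C1–C10. The remaining ring atoms C5 to C10, with oxygen on C6 and C9 and methyl on C8, are the substitution pattern of 2,5-dimethoxytoluene. An intramolecular Buchner reaction of an aryl-tethered 2-diazo-3-ketone closes the cyclopentane through C1–C5 and, by norcaradiene opening, inserts C1 into the benzene ring in the same operation; no ring is closed later. The C4 isopropyl carbinol, set by Sharpless epoxidation, directs the face of carbene addition; the methoxy groups become enol ethers that unmask the C6 and C9 carbonyls.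

Key step: step 9

Remark: atom numbers are C1 (quaternary, methyl), C2 and C3 (cyclopentane CH2), C4 (isopropyl carbinol), C5 (fusion CH), C6 (ester carbon), C7=C8 (ring alkene, methyl on C8), C9 (free carbinol), C10 (ring CH2); the target is (1R,4R,5S,6S,9S); diazoethane is assumed to be prepared from commercial N-ethyl-N-nitrosourea.

Step 1
Reactants: 1 4-methylpent-2-yn-1-ol
Product: 2 (Z)-3-iodo-4-methylpent-2-en-1-ol
Conditions: NaAlH2(OCH2CH2OCH3)2, THF, 0 °C to rt; then I2, −78 to 0 °C
Reagents that add atoms: iodine, II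
Why: Alkoxide-directed trans-hydroalumination of the propargylic alcohol places aluminium on C3 cis to the CH2O group, and iodinolysis with retention should give the (Z)-vinyl iodide (hydroalumination–iodination).

Step 2
Reactants: 3 1-bromo-2,5-dimethoxy-4-methylbenzene
Product: 5 (2,5-dimethoxy-4-methylphenyl)boronic acid, via aryllithium 4 (not isolated)
Conditions: n-BuLi, THF, −78 °C; B(OiPr)3, −78 °C to rt; aq. HCl
Reagents that add atoms: triisopropyl borate, CC(C)OB(OC(C)C)OC(C)C; water, O
Why: Bromine–lithium exchange followed by borylation of the aryllithium and hydrolysis is the standard boronic acid synthesis and fixes the attachment point para to the ring methyl.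

Step 3
Reactants: 2 (Z)-3-iodo-4-methylpent-2-en-1-ol; 5 (2,5-dimethoxy-4-methylphenyl)boronic acid
Product: 6 (Z)-3-(2,5-dimethoxy-4-methylphenyl)-4-methylpent-2-en-1-ol
Conditions: Pd(OAc)2 (3 mol %), SPhos (6 mol %), K3PO4, THF/H2O, 60 °C
Reagents that add atoms: none
Why: Suzuki–Miyaura coupling proceeds with retention of alkene geometry, so the aryl group should end up cis to CH2OH, and the bulky biarylphosphine copes with the ortho-methoxy and isopropyl hindrance.

Step 4
Reactants: 6 (Z)-3-(2,5-dimethoxy-4-methylphenyl)-4-methylpent-2-en-1-ol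
Product: 7 [(2S,3R)-3-(2,5-dimethoxy-4-methylphenyl)-3-(propan-2-yl)oxiran-2-yl]methanol
Conditions: Ti(OiPr)4 (10 mol %), L-(+)-diisopropyl tartrate (12 mol %), t-BuOOH, 4 Å molecular sieves, CH2Cl2, −25 °C; cold buffered work-up, used directly
Reagents that add atoms: tert-butyl hydroperoxide, CC(C)(C)OO
Why: Sharpless asymmetric epoxidation with L-(+)-tartrate delivers oxygen to the alkene face that makes the aryl-bearing carbon R, a choice governed by the allylic alcohol and not by the similar sizes of aryl and isopropyl.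

Step 5
Reactants: 7 [(2S,3R)-3-(2,5-dimethoxy-4-methylphenyl)-3-(propan-2-yl)oxiran-2-yl]methanol
Product: 8 (3R)-3-(2,5-dimethoxy-4-methylphenyl)-4-methylpentane-1,3-diol
Conditions: NaAlH2(OCH2CH2OCH3)2, THF, 0 °C
Reagents that add atoms: none
Why: Alkoxide-directed intramolecular hydride delivery opens the 2,3-epoxy alcohol at C2 to the 1,3-diol (directed epoxide reduction), leaving the tertiary C–O bond and its configuration untouched.

Step 6
Reactants: 8 (3R)-3-(2,5-dimethoxy-4-methylphenyl)-4-methylpentane-1,3-diol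
Product: 9 (3R)-3-(2,5-dimethoxy-4-methylphenyl)-3-hydroxy-4-methylpentanoic acid
Conditions: TEMPO (10 mol %), PhI(OAc)2 (2.2 equiv), MeCN/H2O, rt
Reagents that add atoms: water, O
Why: Oxoammonium (TEMPO) oxidation is selective for the primary alcohol and in water runs on through the aldehyde hydrate to the acid, while the tertiary alcohol cannot be oxidised.

Step 7
Reactants: 9 (3R)-3-(2,5-dimethoxy-4-methylphenyl)-3-hydroxy-4-methylpentanoic acid
Product: 11 (3R)-3-(2,5-dimethoxy-4-methylphenyl)-4-methyl-3-(triethylsilyloxy)pentanoic acid, via bis-silylated acid 10 (not isolated)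
Conditions: Et3SiOTf (2.5 equiv), 2,6-lutidine, CH2Cl2, −78 to 0 °C; then THF/H2O, NaHCO3, rt; acidify to pH 4
Reagents that add atoms: triethylsilyl trifluoromethanesulfonate, CC[Si](CC)(CC)OS(=O)(=O)C(F)(F)F
Why: The silyl triflate silylates the hindered tertiary alcohol and the acid, and only the silyl ester is hydrolysed on aqueous work-up; the oxygen must be capped so that the later carbenoid cannot insert into O–H.

Step 8
Reactants: 11 (3R)-3-(2,5-dimethoxy-4-methylphenyl)-4-methyl-3-(triethylsilyloxy)pentanoic acid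
Product: 13 (5R)-2-diazo-5-(2,5-dimethoxy-4-methylphenyl)-6-methyl-5-(triethylsilyloxy)heptan-3-one, via mixed anhydride 12 (not isolated)
Conditions: i-BuOCOCl, N-methylmorpholine, THF, −20 °C; then diazoethane in Et2O (freshly made from N-ethyl-N-nitrosourea, aq. KOH, 0 °C), −20 to 0 °C
Reagents that add atoms: diazoethane, CC=[N+]=[N-]
Why: Acylation of diazoethane by the mixed anhydride (Arndt–Eistert-type acylation) should give the 2-diazo-3-ketone under non-acidic conditions that spare the tertiary benzylic silyl ether.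

Step 9
Reactants: 13 (5R)-2-diazo-5-(2,5-dimethoxy-4-methylphenyl)-6-methyl-5-(triethylsilyloxy)heptan-3-one
Product: 15 (3R,8aR)-4,7-dimethoxy-6,8a-dimethyl-3-(propan-2-yl)-3-(triethylsilyloxy)-2,3-dihydroazulen-1(8aH)-one, via norcaradiene 14 (not isolated)
Conditions: Rh2(OAc)4 (1 mol %), CH2Cl2, 40 °C, slow addition of 13
Reagents that add atoms: none
Why: Rh2(OAc)4 converts 13 into an electrophilic rhodium carbenoid at C1 that adds across the ipso carbon (future C5) and the unsubstituted ortho carbon (future C10) of the arene to give norcaradiene 14, whose 6π disrotatory electrocyclic opening of the C5–C10 bond should give cycloheptatriene 15; the closest known reaction type is the intramolecular Buchner reaction of 2-diazo-5-arylpentan-3-ones to 8a-methylazulenones. The cyclopentane (C1 to C5) is closed by this carbenoid [2+1] cycloaddition through the C1–C5 bond to the ipso carbon, while the seven-membered ring is not closed separately but results from insertion of C1 into the existing benzene ring. The new quaternary stereocentre C1 is controlled by C4: in the closing conformation the tether stands perpendicular to the arene, the larger isopropyl group lies on the side of the unsubstituted ortho carbon and the silyloxy group on the methoxy side, which places the C1 methyl cis to the silyloxy group and trans to isopropyl, the trans preference known for benzylic substituents in this reaction. The step needs chemoselectivity for arene addition over 1,5 C–H insertion into the isopropyl methine and over oxonium ylide formation, secured by the very electron-rich arene, the gem-disubstituted tether and the hindered silyl ether, and regioselectivity for the unsubstituted ortho carbon, secured by the methoxy group that blocks the other one. Because C1 carries no hydrogen, 1,5-hydrogen shifts cannot scramble the triene, so the two methyl enol ethers stay at C6 and C9.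

Step 10
Reactants: 15 (3R,8aR)-4,7-dimethoxy-6,8a-dimethyl-3-(propan-2-yl)-3-(triethylsilyloxy)-2,3-dihydroazulen-1(8aH)-one
Product: 17 (1R,4R)-6,9-dimethoxy-4-(triethylsilyloxy)dauca-5,7,9-triene (the C2-methylene analogue of 15), via silyl hydrazone 16 (not isolated)
Conditions: TBSNHNHTBS, Sc(OTf)3 (1 mol %), CHCl3, 55 °C; then KOtBu, t-BuOH, DMSO, 23 to 80 °C
Reagents that add atoms: none
Why: The N-silyl hydrazone variant of the Wolff–Kishner reduction removes the C2 carbonyl through an anionic diazene decomposition at moderate temperature; the enol ethers and triene are base-stable and no stereocentre is touched.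

Step 11
Reactants: 17 (1R,4R)-6,9-dimethoxy-4-(triethylsilyloxy)dauca-5,7,9-triene
Product: 18 (1R,4R,5R)-4-hydroxydauc-7-ene-6,9-dione
Conditions: aq. HF (5 %), MeCN, 0 °C to rt
Reagents that add atoms: water, O
Why: Mild aqueous acid hydrolyses both methyl enol ethers to the C6/C9 ene-dione and cleaves the silyl ether; C5 is protonated under equilibrating conditions (it is alpha to the C6 carbonyl) and the trans-fused epimer, with the C6 carbonyl syn to the C4 hydroxyl and anti to isopropyl, is expected to predominate.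

Step 12
Reactants: 18 (1R,4R,5R)-4-hydroxydauc-7-ene-6,9-dione
Product: 19 (1R,4R,5S,6S)-4,6-dihydroxydauc-7-en-9-one
Conditions: Me4NBH(OAc)3, MeCN/AcOH (1:1), −25 °C
Reagents that add atoms: none
Why: In this hydroxyl-directed (Evans–Saksena) reduction the C4 alkoxyborohydride delivers hydride intramolecularly to the C6 carbonyl from the face of the C4 oxygen, which should give the 1,3-anti diol (6S), while the C9 ketone has no directing group and is not reduced.

Step 13
Reactants: 19 (1R,4R,5S,6S)-4,6-dihydroxydauc-7-en-9-one; 20 4-acetoxy-3-methoxybenzoic acid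
Product: 21 (1R,4R,5S,6S)-4-hydroxy-9-oxodauc-7-en-6-yl 4-acetoxy-3-methoxybenzoate
Conditions: DCC, DMAP (cat.), CH2Cl2, 0 °C to rt
Reagents that add atoms: none
Why: Steglich esterification acylates the secondary allylic C6 hydroxyl, and the tertiary C4 hydroxyl is too hindered to react.

Step 14
Reactants: 21 (1R,4R,5S,6S)-4-hydroxy-9-oxodauc-7-en-6-yl 4-acetoxy-3-methoxybenzoate
Product: 22 (1R,4R,5S,6S,9S)-4,9-dihydroxydauc-7-en-6-yl 4-acetoxy-3-methoxybenzoate
Conditions: (R)-2-methyl-CBS-oxazaborolidine (20 mol %), catecholborane, toluene, −78 °C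
Reagents that add atoms: none
Why: Reagent-controlled Corey–Bakshi–Shibata 1,2-reduction of the enone, in which the alpha-methyl alkenyl arm (C8) acts as the large group and C10H2 as the small one, so that the (R)-catalyst should deliver hydride to the face giving the (9S) alcohol cis to the C6 ester.

Step 15
Reactants: 22 (1R,4R,5S,6S,9S)-4,9-dihydroxydauc-7-en-6-yl 4-acetoxy-3-methoxybenzoate
Product: 23 (1R,4R,5S,6S,9S)-4,9-dihydroxydauc-7-en-6-yl 4-hydroxy-3-methoxybenzoate (CNP0189996.2)
Conditions: pyrrolidine, CH2Cl2, 0 °C to rt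
Reagents that add atoms: none
Why: Aminolysis cleaves the phenolic acetate much faster than the hindered, electron-rich allylic benzoate, releasing the free phenol without touching the stereocentres.

Compound list
1 | 4-methylpent-2-yn-1-ol | CC(C)C#CCO | starting material
2 | (Z)-3-iodo-4-methylpent-2-en-1-ol | OC/C=C(\I)C(C)C | intermediate
3 | 1-bromo-2,5-dimethoxy-4-methylbenzene | COc1cc(C)c(OC)cc1Br | starting material
4 | (2,5-dimethoxy-4-methylphenyl)lithium | COc1cc(C)c(OC)cc1[Li] | intermediate
5 | (2,5-dimethoxy-4-methylphenyl)boronic acid | COc1cc(C)c(OC)cc1B(O)O | intermediate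
6 | (Z)-3-(2,5-dimethoxy-4-methylphenyl)-4-methylpent-2-en-1-ol | OC/C=C(\c1cc(OC)c(C)cc1OC)C(C)C | intermediate
7 | [(2S,3R)-3-(2,5-dimethoxy-4-methylphenyl)-3-(propan-2-yl)oxiran-2-yl]methanol | OC[C@@H]1O[C@]1(C(C)C)c2cc(OC)c(C)cc2OC | intermediate
8 | (3R)-3-(2,5-dimethoxy-4-methylphenyl)-4-methylpentane-1,3-diol | OCC[C@@](O)(C(C)C)c1cc(OC)c(C)cc1OC | intermediate
9 | (3R)-3-(2,5-dimethoxy-4-methylphenyl)-3-hydroxy-4-methylpentanoic acid | OC(=O)C[C@@](O)(C(C)C)c1cc(OC)c(C)cc1OC | intermediate
10 | triethylsilyl (3R)-3-(2,5-dimethoxy-4-methylphenyl)-4-methyl-3-(triethylsilyloxy)pentanoate | CC[Si](CC)(CC)OC(=O)C[C@@](O[Si](CC)(CC)CC)(C(C)C)c1cc(OC)c(C)cc1OC | intermediate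
11 | (3R)-3-(2,5-dimethoxy-4-methylphenyl)-4-methyl-3-(triethylsilyloxy)pentanoic acid | OC(=O)C[C@@](O[Si](CC)(CC)CC)(C(C)C)c1cc(OC)c(C)cc1OC | intermediate
12 | mixed anhydride of 11 with isobutyl carbonic acid | CC(C)COC(=O)OC(=O)C[C@@](O[Si](CC)(CC)CC)(C(C)C)c1cc(OC)c(C)cc1OC | intermediate
13 | (5R)-2-diazo-5-(2,5-dimethoxy-4-methylphenyl)-6-methyl-5-(triethylsilyloxy)heptan-3-one | CC(=[N+]=[N-])C(=O)C[C@@](O[Si](CC)(CC)CC)(C(C)C)c1cc(OC)c(C)cc1OC | intermediate
14 | norcaradiene valence tautomer of 15 (cyclopropane C1–C5–C10 cis-fused to the dimethoxycyclohexadiene and to the cyclopentanone, C1 methyl on the diene side) | COC1=CC(C)=C(OC)[C@@H]2[C@@]3(C)C(=O)C[C@@](O[Si](CC)(CC)CC)(C(C)C)[C@@]123 | intermediate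
15 | (3R,8aR)-4,7-dimethoxy-6,8a-dimethyl-3-(propan-2-yl)-3-(triethylsilyloxy)-2,3-dihydroazulen-1(8aH)-one | COC=2C=C(C)C(OC)=C[C@@]3(C)C(=O)C[C@@](O[Si](CC)(CC)CC)(C(C)C)C=23 | intermediate
16 | N-(tert-butyldimethylsilyl)hydrazone of 15 at C2 (N–N anti to C1) | COC=2C=C(C)C(OC)=C[C@@]3(C)/C(=N/N[Si](C)(C)C(C)(C)C)C[C@@](O[Si](CC)(CC)CC)(C(C)C)C=23 | intermediate
17 | (1R,4R)-6,9-dimethoxy-4-(triethylsilyloxy)dauca-5,7,9-triene | COC=2C=C(C)C(OC)=C[C@@]3(C)CC[C@@](O[Si](CC)(CC)CC)(C(C)C)C=23 | intermediate
18 | (1R,4R,5R)-4-hydroxydauc-7-ene-6,9-dione (trans ring fusion) | O=C2C=C(C)C(=O)C[C@@]3(C)CC[C@@](O)(C(C)C)[C@H]23 | intermediate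
19 | (1R,4R,5S,6S)-4,6-dihydroxydauc-7-en-9-one | O[C@H]2C=C(C)C(=O)C[C@@]3(C)CC[C@@](O)(C(C)C)[C@H]23 | intermediate
20 | 4-acetoxy-3-methoxybenzoic acid | CC(=O)Oc1ccc(cc1OC)C(O)=O | starting material
21 | (1R,4R,5S,6S)-4-hydroxy-9-oxodauc-7-en-6-yl 4-acetoxy-3-methoxybenzoate | CC(=O)Oc1ccc(cc1OC)C(=O)O[C@H]2C=C(C)C(=O)C[C@@]3(C)CC[C@@](O)(C(C)C)[C@H]23 | intermediate
22 | (1R,4R,5S,6S,9S)-4,9-dihydroxydauc-7-en-6-yl 4-acetoxy-3-methoxybenzoate | CC(=O)Oc1ccc(cc1OC)C(=O)O[C@H]2C=C(C)[C@@H](O)C[C@@]3(C)CC[C@@](O)(C(C)C)[C@H]23 | intermediate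
23 | (1R,4R,5S,6S,9S)-4,9-dihydroxydauc-7-en-6-yl 4-hydroxy-3-methoxybenzoate | COc1cc(C(=O)O[C@H]2C=C(C)[C@@H](O)C[C@@]3(C)CC[C@@](O)(C(C)C)[C@H]23)ccc1O | target

Total step count: 15. Longest linear sequence: 14 steps (steps 1 and 3 to 15; step 2 is a one-step side branch).

Steps most likely to fail

Step 9. The carbenoid may be diverted before it reaches the arene, by 1,5 C–H insertion into the isopropyl methine or by attack on the silyl ether oxygen, or it may add to the wrong face, giving the C1 epimer. The fallback carries the C4 oxygen as the epoxide, where a ylide would need a four-membered ring and the isopropyl group is held trans to the carbenoid arm, and it removes the C2 oxygen by transposition. It sets out from 7 and returns at 18.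
- Oxidation of 7 (TEMPO, PhI(OAc)2, buffered MeCN/H2O, handled as the potassium salt) should give (2R,3R)-3-(2,5-dimethoxy-4-methylphenyl)-3-(propan-2-yl)oxirane-2-carboxylic acid F1.
- Mixed-anhydride activation and diazoethane, as in step 8, should give the epoxy diazoketone F2.
- Rh2(OAc)4 in CH2Cl2 should give the epoxide-fused azulenone F3.
- Wharton transposition (N2H4·H2O, Et3N, MeCN) should give the C2=C3 allylic alcohol F4 with the free C4 hydroxyl.
- Diimide (2-nitrobenzenesulfonylhydrazide, Et3N, CH2Cl2) should reduce only the disubstituted cyclopentene to the triene alcohol F5.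
- Aqueous acid, as in step 11, then gives 18.

Step 14. Hydride delivery to C9 from the face syn to the angular C1 methyl may be disfavoured, so that catalyst and substrate are mismatched and the 9-epimer forms. The fallback inverts the carbinol instead of forcing the reduction. It sets out from 21 and returns at 23.
- Luche reduction (NaBH4, CeCl3·7H2O, MeOH, −78 °C) should give the substrate-controlled (9R)-alcohol F6.
- Mitsunobu reaction with formic acid (PPh3, DIAD, THF, 0 °C) should give the inverted (9S)-formate F7.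
- Pyrrolidine in MeOH cleaves the formate and the phenolic acetate together to give 23.

Step 10. Hydrazone formation at the hindered C2 ketone next to quaternary C1 may stall, or the base may cause beta-elimination of the C4 silyloxy group. The fallback removes the oxygen through the enol triflate. It sets out from 15 and returns at 17.
- KN(SiMe3)2 and PhNTf2 (THF, −78 °C) should give the C2 enol triflate F8.
- Palladium-catalysed formate reduction (Pd(OAc)2, PPh3, Bu3N, HCO2H, DMF, 60 °C) should give the cyclopentene F9.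
- Diimide (2-nitrobenzenesulfonylhydrazide, Et3N, CH2Cl2) saturates only the disubstituted C2=C3 bond to give 17.

Further compounds
F1 | step 9 | (2R,3R)-3-(2,5-dimethoxy-4-methylphenyl)-3-(propan-2-yl)oxirane-2-carboxylic acid | OC(=O)[C@@H]1O[C@]1(C(C)C)c2cc(OC)c(C)cc2OC
F2 | step 9 | 2-diazo-1-[(2R,3R)-3-(2,5-dimethoxy-4-methylphenyl)-3-(propan-2-yl)oxiran-2-yl]propan-1-one | CC(=[N+]=[N-])C(=O)[C@@H]1O[C@]1(C(C)C)c2cc(OC)c(C)cc2OC
F3 | step 9 | C3–C4 epoxide analogue of 15 (C2 ketone, C1 methyl cis to the epoxide oxygen, bis(methyl enol ether) triene) | COC=2C=C(C)C(OC)=C[C@@]3(C)C(=O)[C@@H]4O[C@]4(C(C)C)C=23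
F4 | step 9 | (1R,4S)-6,9-dimethoxydauca-2,5,7,9-tetraen-4-ol | COC=2C=C(C)C(OC)=C[C@@]3(C)C=C[C@@](O)(C(C)C)C=23
F5 | step 9 | (1R,4R)-6,9-dimethoxydauca-5,7,9-trien-4-ol | COC=2C=C(C)C(OC)=C[C@@]3(C)CC[C@@](O)(C(C)C)C=23
F6 | step 14 | (1R,4R,5S,6S,9R)-4,9-dihydroxydauc-7-en-6-yl 4-acetoxy-3-methoxybenzoate (9-epimer of 22) | CC(=O)Oc1ccc(cc1OC)C(=O)O[C@H]2C=C(C)[C@H](O)C[C@@]3(C)CC[C@@](O)(C(C)C)[C@H]23
F7 | step 14 | (1R,4R,5S,6S,9S)-9-formyloxy-4-hydroxydauc-7-en-6-yl 4-acetoxy-3-methoxybenzoate | CC(=O)Oc1ccc(cc1OC)C(=O)O[C@H]2C=C(C)[C@@H](OC=O)C[C@@]3(C)CC[C@@](O)(C(C)C)[C@H]23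
F8 | step 10 | C2 enol triflate of 15 (C2=C3 alkene bearing OTf on C2) | COC=2C=C(C)C(OC)=C[C@@]3(C)C(OS(=O)(=O)C(F)(F)F)=C[C@@](O[Si](CC)(CC)CC)(C(C)C)C=23
F9 | step 10 | (1R,4S)-6,9-dimethoxy-4-(triethylsilyloxy)dauca-2,5,7,9-tetraene | COC=2C=C(C)C(OC)=C[C@@]3(C)C=C[C@@](O[Si](CC)(CC)CC)(C(C)C)C=23
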